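## Analysis of the target

The target 26 is a 3,8''-linked biflavonoid. A naringenin-type flavanone (ring A with O5 and O7, pyranone ring C, a 4-hydroxyphenyl ring B on C2) is bonded through C3 to C8'' of a luteolin-type flavone whose O7'' carries a hydrogen sulfate. There are two adjacent stereocentres, C2 (R) and C3 (S), with the two aryl groups trans on ring C. C3 is α to the C4 ketone and bears an aryl group, so it is epimerisable and should settle trans; C2 is therefore the one centre that needs absolute control. The sensitive groups are the aryl sulfate monoester (acid-labile), the catechol and the other free phenols, and the β-aryloxy ketone of ring C, which can open by retro-oxa-Michael reaction under base and so erase C2. Three things make the synthesis hard: the C3–C8'' bond joins a tertiary carbon to an arene carbon flanked by O7'' and O1''; O7'' must be told apart from six other phenolic oxygens; and C2 must be formed as one enantiomer next to a very bulky C3 substituent. The strategy rests on one feature: C2 is a benzylic ether carbon (bonded to O1 and to ring B), and C3 lies between the aroyl carbon C4 and the flavone carbon C8''. C3 can therefore be the carbene carbon of a diazo ketone and C2 the CH2 of a 4-(benzyloxy)benzyl ether on ring A, so that ring C closes by forming the C2–C3 bond.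

## Retrosynthetic reasoning

**Benzyl ethers (26 from 25).** All phenols other than O5 and O7'' are carried as benzyl ethers to the end, so the last operation is one hydrogenolysis of sulfate 25. Only C–O bonds to benzylic carbons are cut; the sulfate and both stereocentres are already in place.

**O7''–S (25 from 24).** The sulfate is attached to diol 24. Its O7''–H is free and acidic, while O5–H is locked in a hydrogen bond to the C4 carbonyl and is the least reactive phenol of the molecule. The selectivity therefore comes from the structure and needs no extra protecting group.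

**O5–Si and O7''–Si (24 from 23).** Both silyl ethers of flavanone 23 are removed in one operation. They are the two oxygen substituents that sit next to the reacting carbons of the key step, and silyl groups are chosen there because they offer no activated C–H bond.

**C2–C3 (23 from 21).** This is the strategic cut. Opening ring C between C2 and C3 gives diazo ketone 21, an open deoxybenzoin with no stereocentre, in which C3 is the diazo carbon and C2 is the CH2 of the single 4-(benzyloxy)benzyl ether on ring A. The forward reaction has to generate the carbene at C3, insert it into one C–H bond of that CH2 group with control of the C2 configuration, and leave C3 to equilibrate to trans (through the cis epimer 22).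

**C3=N2 (21 from 20).** The diazo group goes back to the methylene of ketone 20, which is acidic enough (aryl and aroyl on the same carbon) for a direct diazo transfer.

**Ring-A ethers (20 from 19, 19 from 17 and 18, 17 from 16).** Ring A needs three different oxygen substituents: a silyl ether on O5, the 4-(benzyloxy)benzyl ether on the oxygen that becomes O1, and a benzyl ether on O7. The ketone itself tells them apart. In triol 16 the para hydroxyl is the only one without a hydrogen bond to the carbonyl and is benzylated first (17). One ortho hydroxyl is then alkylated with chloride 18 (19), and the last, chelated hydroxyl is silylated (20). Each group is introduced once, in its own step, and no symmetric ring-A building block has to be desymmetrised.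

**C4–C4a (16 from 13 and 14).** Cutting the bond between the carbonyl carbon and ring A gives phloroglucinol 14 as the carbon nucleophile and nitrile 13 as the acyl equivalent, joined through ketimine 15. Free phloroglucinol is used because the three hydroxyl groups can only be differentiated once the acyl group is on the ring. The nitrile allows the bond to form at 0 °C without a strong Lewis acid, which the benzyl ethers of the flavone would not tolerate.

**C≡N (13 from 11).** Nitrile 13 comes from aldehyde 11 by condensation and elimination through oxime derivative 12, with no change in the carbon skeleton.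

**C8''–CH2 (11 from 9 via 10, 9 from 8, 8 from 7).** The hindered bond at C8'' is made early as a simple aryl–CH2 bond. Aldehyde 11 arises by oxidative cleavage of the allyl group of 9 (through diol 10), and 9 is the silyl ether of phenol 8. Phenol 8 comes from allyl ether 7 by a [3,3]-sigmatropic shift, which moves the allyl group from O7'' to C8'' and frees O7''–H for the silyl group in the same step. The allyl group is thus both the temporary O7'' protecting group and the carbon source for C3 and C4.

**Flavone pyranone (7 from 6 from 5, from 3 and 4).** The pyranone is cut at O1''–C2'' (cyclodehydration of diketone 6) and at the C–C bond of the diketone that the acyl shift in ester 5 forms. Ester 5 is made from phenol 3 and acid 4. This base-then-acid sequence tolerates the allyl ether, which an iodine-mediated chalcone cyclisation would put at risk.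

**Ring ethers (3 from 2 from 1).** The oxygens of 1 are told apart by the hydrogen bonds to the acetyl group: the free 4-OH is allylated first (2), then one ortho OH is benzylated (3), and the last ortho OH stays free for ring closure.

## Alternatives that were turned down

**Alternative 1:** Ring A is delivered as an aryne onto an open aldol chain; the cuts are O1–C8a and C4–C4a. In the forward step fluoride frees the C2 alkoxide of a silylated anti-aldol adduct on a thiazolidinethione auxiliary and generates the aryne. The alkoxide adds to the aryne, and the aryl anion attacks the acyl-auxiliary carbonyl to give the protected flavanone–flavone A1.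
- For it: both stereocentres are set by auxiliary-controlled aldol chemistry with a predictable sense before the ring is formed, and the regiochemistry of addition to the alkoxy-substituted aryne fits the target. On certainty of absolute configuration it is stronger than the chosen route.
- Against it: the freed aldolate has an α-aryl group and is prone to retro-aldol cleavage and C3 epimerisation. A secondary alkoxide must capture a short-lived aryne intermolecularly. The anti-aldol of a di-ortho-substituted arylacetyl unit is itself doubtful. The allyl group on O7'' of A1 needs a separate removal.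
- Comparison: the chosen route uses a stereocentre-free precursor that cannot fragment, needs no stoichiometric auxiliary, and sets C2 with a catalyst.

**Alternative 2:** O7'' and C3 are tied by a temporary lactone carbonyl; the cuts are O1–C2 and C3–C4. A ring-A salicylaldehyde and a benzylidene lactone of the flavone react under a cinchona-derived squaramide base. The phenol adds to the benzylidene carbon, the lactone enolate adds to the aldehyde, and ring C closes as the spiro-lactone flavan-4-ol A2.
- For it: the step is metal-free and uses no diazo compound, and oxa-Michael/aldol cascades of salicylaldehydes are well developed. Opening the lactone later frees O7''–H alone for sulfation. On that point it is cleaner than the chosen route, where O7''–H is sulfated beside a chelated O5–H.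
- Against it: a quaternary spiro centre must be built on a tetrasubstituted, electron-rich acceptor, where the oxa-Michael step is reversible. Two of the three new stereocentres of A2 are made only to be erased. Oxidation at C4, lactone opening and decarboxylation follow, and the β-keto acid stage invites retro-oxa-Michael loss of C2.
- Comparison: the chosen route forms C2–C3 directly at the ketone oxidation level and needs three steps after the key step.

**Alternative 3:** The polarity at C4 is reversed; the cut is C3–C4. A chiral triazolium-derived carbene converts a ring-A aldehyde into an acyl anion equivalent that adds to a flavon-8-yl ketone, giving the 3-hydroxyflavanone–flavone A3.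
- For it: carbene-catalysed intramolecular crossed benzoin closure to 3-hydroxychroman-4-ones is among the best-developed enantioselective routes to this ring. On catalyst precedent for that bond it is stronger than the chosen route.
- Against it: the stereocentre the catalyst sets (C3) is removed afterwards by deoxygenation. C2 is already present in the precursor, α to a ketone, and can only be controlled through a dynamic resolution. The electrophile is a di-ortho-substituted aryl ketone. Reductive removal of the tertiary hydroxyl next to the β-aryloxy group risks ring opening. A3 also still carries an allyl group on O7''.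
- Comparison: the chosen route makes the surviving centre C2 in the key step itself and has no redox correction at C3.

Key step: step 15

Remarks and assumptions:
- Abbreviations: PBB = 4-(benzyloxy)benzyl, i.e. [4-(benzyloxy)phenyl]methyl. Fl = 5-(benzyloxy)-2-[3,4-bis(benzyloxy)phenyl]-4-oxo-7-[(triisopropylsilyl)oxy]-4H-chromen-8-yl. ArA = 4-(benzyloxy)-2-(PBB-oxy)-6-[(triisopropylsilyl)oxy]phenyl.
- Locants: unprimed and single-primed for the flavanone, double-primed for the flavone core, triple-primed for its catechol ring.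
- Assumption on the ring-A phenols: in ketones 16, 17 and 19 the hydroxyl groups ortho to the carbonyl are taken to be hydrogen-bonded as in 1, so that the order para, ortho, ortho of steps 1 and 2 holds again in steps 11 to 13.
- Assumption on the catalyst: Rh2(S-PTTL)4 is taken to select the benzylic hydrogen that leads to (2R). If the sense proves opposite, Rh2(R-PTTL)4 is used and nothing else changes.
- Assumption on the sulfate: the monoesters 25 and 26 are drawn as hydrogen sulfates, as in the target structure. They would be handled as pyridinium or sodium salts, and the acid form is released at the end on an acidic ion-exchange resin.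

## Route

Step 1
Reactants: 1 2,4,6-trihydroxyacetophenone
Product: 2 1-[2,6-dihydroxy-4-(prop-2-en-1-yloxy)phenyl]ethan-1-one
Conditions: allyl bromide (1.0 equiv), K2CO3 (1.0 equiv), acetone, rt
Reagents that add atoms: allyl bromide, C=CCBr
Why: Williamson etherification; the 4-OH is the most acidic hydroxyl and the only one not hydrogen-bonded to the acetyl group, so one equivalent of base and halide should alkylate it first, and over-alkylated material is removed by chromatography.

Step 2
Reactants: 2 1-[2,6-dihydroxy-4-(prop-2-en-1-yloxy)phenyl]ethan-1-one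
Product: 3 1-[2-(benzyloxy)-6-hydroxy-4-(prop-2-en-1-yloxy)phenyl]ethan-1-one
Conditions: BnBr (1.05 equiv), K2CO3, DMF, rt
Reagents that add atoms: benzyl bromide, BrCc1ccccc1
Why: Williamson etherification; once one ortho oxygen is benzylated the last OH is held in a strong hydrogen bond to the ketone and should stay free under these mild conditions.

Step 3
Reactants: 3 1-[2-(benzyloxy)-6-hydroxy-4-(prop-2-en-1-yloxy)phenyl]ethan-1-one; 4 3,4-bis(benzyloxy)benzoic acid
Product: 5 2-acetyl-3-(benzyloxy)-5-(prop-2-en-1-yloxy)phenyl 3,4-bis(benzyloxy)benzoate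
Conditions: DIC, DMAP (0.2 equiv), CH2Cl2, rt
Reagents that add atoms: none
Why: Steglich esterification; the acylpyridinium intermediate is reactive enough for the hydrogen-bonded, flanked phenol.

Step 4
Reactants: 5 2-acetyl-3-(benzyloxy)-5-(prop-2-en-1-yloxy)phenyl 3,4-bis(benzyloxy)benzoate
Product: 6 1-[2-(benzyloxy)-6-hydroxy-4-(prop-2-en-1-yloxy)phenyl]-3-[3,4-bis(benzyloxy)phenyl]propane-1,3-dione
Conditions: KOtBu (2.5 equiv), THF, 0 °C to rt; aq. NH4Cl
Reagents that add atoms: none
Why: Baker–Venkataraman rearrangement; the acetyl enolate attacks the neighbouring aryl ester through a six-membered transition state and the aroyl group moves from O to C, while allyl and benzyl ethers are inert to the alkoxide in THF.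

Step 5
Reactants: 6 1-[2-(benzyloxy)-6-hydroxy-4-(prop-2-en-1-yloxy)phenyl]-3-[3,4-bis(benzyloxy)phenyl]propane-1,3-dione
Product: 7 5-(benzyloxy)-2-[3,4-bis(benzyloxy)phenyl]-7-(prop-2-en-1-yloxy)-4H-chromen-4-one
Conditions: p-TsOH·H2O (0.1 equiv), toluene, 90 °C
Reagents that add atoms: none
Why: Acid-catalysed cyclodehydration of the 2-hydroxyaryl 1,3-diketone closes the pyranone of the flavone; catalytic sulfonic acid at this temperature should leave the aryl benzyl and allyl ethers intact.

Step 6
Reactants: 7 5-(benzyloxy)-2-[3,4-bis(benzyloxy)phenyl]-7-(prop-2-en-1-yloxy)-4H-chromen-4-one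
Product: 8 5-(benzyloxy)-2-[3,4-bis(benzyloxy)phenyl]-7-hydroxy-8-(prop-2-en-1-yl)-4H-chromen-4-one
Conditions: N,N-diethylaniline, 200 °C, argon, sealed tube
Reagents that add atoms: none
Why: Aromatic Claisen rearrangement ([3,3]-sigmatropic shift, then tautomerisation); in 7-allyloxychromones the C7–C8 bond has the higher double-bond character, so the allyl group should go to C8'' and not to C6'', and O7''–H is set free.

Step 7
Reactants: 8 5-(benzyloxy)-2-[3,4-bis(benzyloxy)phenyl]-7-hydroxy-8-(prop-2-en-1-yl)-4H-chromen-4-one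
Product: 9 5-(benzyloxy)-2-[3,4-bis(benzyloxy)phenyl]-8-(prop-2-en-1-yl)-7-[(triisopropylsilyl)oxy]-4H-chromen-4-one
Conditions: TIPSCl, imidazole, DMF, rt to 40 °C
Reagents that add atoms: triisopropylsilyl chloride, CC(C)[Si](Cl)(C(C)C)C(C)C
Why: Silylation of the acidic 7''-OH; the silyl ether stops the phenol from cyclising onto the side chain once it is oxidised, and it is the group that will sit next to the carbene and later give way to the sulfate.

Step 8
Reactants: 9 5-(benzyloxy)-2-[3,4-bis(benzyloxy)phenyl]-8-(prop-2-en-1-yl)-7-[(triisopropylsilyl)oxy]-4H-chromen-4-one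
Product: 11 Fl-acetaldehyde (2-{5-(benzyloxy)-2-[3,4-bis(benzyloxy)phenyl]-4-oxo-7-[(triisopropylsilyl)oxy]-4H-chromen-8-yl}acetaldehyde), via racemic diol 10 (not isolated)
Conditions: OsO4 (2 mol %), NaIO4 (4 equiv), 2,6-lutidine, dioxane/H2O 3:1, rt
Reagents that add atoms: osmium tetroxide (catalytic oxygen carrier), O=[Os](=O)(=O)=O; sodium periodate (terminal oxidant), [Na+].[O-]I(=O)(=O)=O
Why: Johnson–Lemieux oxidative cleavage; OsO4 dihydroxylates the terminal alkene and NaIO4 cleaves the diol and reoxidises osmium, while the electron-poor C2''=C3'' bond of the pyranone and the benzyl ethers should not react.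

Step 9
Reactants: 11 Fl-acetaldehyde
Product: 13 Fl-acetonitrile (2-{5-(benzyloxy)-2-[3,4-bis(benzyloxy)phenyl]-4-oxo-7-[(triisopropylsilyl)oxy]-4H-chromen-8-yl}acetonitrile), via O-phosphinyl oxime 12 (not isolated)
Conditions: Ph2P(O)ONH2 (1.2 equiv), toluene, 85 °C
Reagents that add atoms: O-(diphenylphosphinyl)hydroxylamine, NOP(=O)(c1ccccc1)c1ccccc1
Why: Aldehyde-to-nitrile conversion by condensation and elimination; the aldehyde forms the O-phosphinyl aldoxime 12, which loses diphenylphosphinic acid on heating. The medium is neutral and anhydrous, so the aryl silyl ether, the benzyl ethers and the enolisable CH2 group should not be affected.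

Step 10
Reactants: 13 Fl-acetonitrile; 14 phloroglucinol (benzene-1,3,5-triol)
Product: 16 2-Fl-1-(2,4,6-trihydroxyphenyl)ethan-1-one, via ketimine 15 (not isolated)
Conditions: 14 (1.5 equiv, anhydrous), ZnCl2 (1.0 equiv), HCl (g), Et2O/1,4-dioxane, 0 °C to rt; then H2O, 70 °C
Reagents that add atoms: water, O
Why: Hoesch reaction; the nitrile activated by HCl and ZnCl2 is attacked by a ring carbon of phloroglucinol, the most reactive arene for this acylation, and the ketimine 15 separates as its hydrochloride, which is deactivated toward a second acylation and is hydrolysed to the ketone by warm water. Anhydrous HCl at 0 °C should not cleave aryl benzyl ethers, and the hindered aryl triisopropylsilyl ether is among the most acid-stable silyl ethers.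

Step 11
Reactants: 16 2-Fl-1-(2,4,6-trihydroxyphenyl)ethan-1-one
Product: 17 1-[4-(benzyloxy)-2,6-dihydroxyphenyl]-2-Fl-ethan-1-one
Conditions: BnBr (1.0 equiv), K2CO3 (1.0 equiv), acetone, rt
Reagents that add atoms: benzyl bromide, BrCc1ccccc1
Why: Williamson etherification, selective as in step 1; the para hydroxyl is the most acidic and the only one not hydrogen-bonded to the ketone, and the benzylic CH2 of the ketone is far less acidic than the phenols, so carbonate should not cause C-alkylation.

Step 12
Reactants: 17 1-[4-(benzyloxy)-2,6-dihydroxyphenyl]-2-Fl-ethan-1-one; 18 4-(benzyloxy)benzyl chloride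
Product: 19 1-[4-(benzyloxy)-2-hydroxy-6-(PBB-oxy)phenyl]-2-Fl-ethan-1-one
Conditions: 18 (1.05 equiv), K2CO3 (1.2 equiv), acetone, 50 °C
Reagents that add atoms: none
Why: Williamson etherification, selective as in step 2; the reactive 4-alkoxybenzyl chloride alkylates one of the two equivalent ortho hydroxyls, after which the remaining one is held in a hydrogen bond to the ketone and should stay free.

Step 13
Reactants: 19 1-[4-(benzyloxy)-2-hydroxy-6-(PBB-oxy)phenyl]-2-Fl-ethan-1-one
Product: 20 1-ArA-2-Fl-ethan-1-one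
Conditions: TIPSOTf (1.2 equiv), 2,6-lutidine, CH2Cl2, −20 to 0 °C
Reagents that add atoms: triisopropylsilyl trifluoromethanesulfonate, CC(C)[Si](OS(=O)(=O)C(F)(F)F)(C(C)C)C(C)C
Why: Silylation of the hydrogen-bonded phenol with the silyl triflate, which is reactive enough where the chloride would be slow; with the weak, hindered base at low temperature the phenol should react well before the twisted, di-ortho-substituted ketone is enolised.

Step 14
Reactants: 20 1-ArA-2-Fl-ethan-1-one
Product: 21 2-diazo-1-ArA-2-Fl-ethan-1-one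
Conditions: 4-acetamidobenzenesulfonyl azide, DBU, MeCN, 0 °C to rt
Reagents that add atoms: 4-acetamidobenzenesulfonyl azide, CC(=O)Nc1ccc(cc1)S(=O)(=O)N=[N+]=[N-]
Why: Regitz diazo transfer; the methylene between the aroyl group and the flavone ring is deprotonated by DBU, the enolate attacks the terminal nitrogen of the sulfonyl azide and the sulfonamide is lost. Deoxybenzoins are standard substrates.

Step 15
Reactants: 21 2-diazo-1-ArA-2-Fl-ethan-1-one
Product: 23 (2R,3S)-7-(benzyloxy)-2-[4-(benzyloxy)phenyl]-3-Fl-5-[(triisopropylsilyl)oxy]-2,3-dihydro-4H-chromen-4-one, via cis epimer 22 (not isolated)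
Conditions: Rh2(S-PTTL)4, dirhodium tetrakis[N-phthaloyl-(S)-tert-leucinate] (2 mol %), CH2Cl2, −20 °C to rt, slow addition of 21; then Et3N (0.5 equiv), rt
Reagents that add atoms: none
Why: Loss of N2 from 21 on the divalent rhodium centre of Rh2(S-PTTL)4 gives a rhodium carbene at C3 with an aryl donor and an aroyl acceptor; its vacant orbital engages the hydridic C–H bond of the ortho O–CH2 group of ring A in a concerted, asynchronous three-centre transition state, which forms the C2–C3 bond and releases the catalyst. The closest known reaction type is the dirhodium carboxylate-catalysed insertion of carbenes from 2-alkoxyphenyl α-diazo ketones into the ether C–H bond to give chroman-4-ones, together with the insertion of aryl-substituted carbenes into benzyl ethers to give dihydrobenzofurans. Ring C closes as a six-membered ring by 1,6-insertion (C3, C4, C4a, C8a, O1, C2); a five-membered mode does not exist on this tether because the fifth atom is O1 itself. C2 is set by the chiral carboxylate ligands, which tell apart the two enantiotopic hydrogens of the CH2 group, the insertion going with retention at carbon. C3 is an α-aryl ketone carbon and is set under thermodynamic control: Et3N equilibrates any cis epimer 22 to the trans isomer 23 with both aryl groups equatorial. The step needs site selectivity, which the substrate secures because the CH2 of the PBB ether is the only activated C–H bond within reach: O5 and O7'' carry silyl groups with unactivated C–H bonds only, the para benzyl ether cannot reach the carbene, and the benzyl ethers on O5'' and on the catechol ring are remote. It also needs chemoselectivity against attack of O1 on the carbene, which the less electrophilic donor/acceptor carbene and the crowded, weakly basic aryl ether oxygen should hold back.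

Step 16
Reactants: 23 (2R,3S)-7-(benzyloxy)-2-[4-(benzyloxy)phenyl]-3-Fl-5-[(triisopropylsilyl)oxy]-2,3-dihydro-4H-chromen-4-one
Product: 24 (2R,3S)-7-(benzyloxy)-3-{5-(benzyloxy)-2-[3,4-bis(benzyloxy)phenyl]-7-hydroxy-4-oxo-4H-chromen-8-yl}-2-[4-(benzyloxy)phenyl]-5-hydroxy-2,3-dihydro-4H-chromen-4-one
Conditions: TBAF, AcOH (1:1, 3 equiv), THF, 0 °C to rt
Reagents that add atoms: none
Why: Fluoride-mediated cleavage of both aryl silyl ethers; acetic acid buffers the phenoxides so that the β-aryloxy ketone is not opened by retro-oxa-Michael reaction, and both stereocentres stay untouched.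

Step 17
Reactants: 24 (2R,3S)-7-(benzyloxy)-3-{5-(benzyloxy)-2-[3,4-bis(benzyloxy)phenyl]-7-hydroxy-4-oxo-4H-chromen-8-yl}-2-[4-(benzyloxy)phenyl]-5-hydroxy-2,3-dihydro-4H-chromen-4-one
Product: 25 5-(benzyloxy)-8-{(2R,3S)-7-(benzyloxy)-2-[4-(benzyloxy)phenyl]-5-hydroxy-4-oxo-3,4-dihydro-2H-chromen-3-yl}-2-[3,4-bis(benzyloxy)phenyl]-4-oxo-4H-chromen-7-yl hydrogen sulfate
Conditions: SO3·pyridine (1.5 equiv), pyridine, 0 °C to rt
Reagents that add atoms: sulfur trioxide–pyridine complex, [O-]S(=O)(=O)[n+]1ccccc1
Why: O-sulfation of a phenol with the SO3·pyridine complex; O7''–H is free and acidic, whereas O5–H is held in a six-membered hydrogen bond to the C4 carbonyl and is the kind of flavanone hydroxyl that resists sulfation with SO3–amine complexes at room temperature, so a small excess of reagent should react at O7'' only.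

Step 18
Reactants: 25 5-(benzyloxy)-8-{(2R,3S)-7-(benzyloxy)-2-[4-(benzyloxy)phenyl]-5-hydroxy-4-oxo-3,4-dihydro-2H-chromen-3-yl}-2-[3,4-bis(benzyloxy)phenyl]-4-oxo-4H-chromen-7-yl hydrogen sulfate
Product: 26 2-(3,4-dihydroxyphenyl)-8-[(2R,3S)-5,7-dihydroxy-2-(4-hydroxyphenyl)-4-oxo-3,4-dihydro-2H-chromen-3-yl]-5-hydroxy-4-oxo-4H-chromen-7-yl hydrogen sulfate (CNP0314990.1)
Conditions: H2 (1 atm), Pd/C (10 %), THF/MeOH, rt; then sulfonic acid resin (H+ form), 0 °C
Reagents that add atoms: none
Why: Hydrogenolysis of benzylic C–O bonds on Pd/C; the five benzyl ethers are cleaved to toluene. Aryl sulfate monoesters and the flavone double bond should not be reduced at 1 atm and room temperature, and neither stereocentre is touched.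

## Compound list

1 | 2,4,6-trihydroxyacetophenone | CC(=O)c1c(O)cc(O)cc1O | starting material
2 | 1-[2,6-dihydroxy-4-(prop-2-en-1-yloxy)phenyl]ethan-1-one | CC(=O)c1c(O)cc(OCC=C)cc1O | intermediate
3 | 1-[2-(benzyloxy)-6-hydroxy-4-(prop-2-en-1-yloxy)phenyl]ethan-1-one | CC(=O)c1c(O)cc(OCC=C)cc1OCc1ccccc1 | intermediate
4 | 3,4-bis(benzyloxy)benzoic acid | OC(=O)c1ccc(OCc2ccccc2)c(OCc2ccccc2)c1 | starting material
5 | 2-acetyl-3-(benzyloxy)-5-(prop-2-en-1-yloxy)phenyl 3,4-bis(benzyloxy)benzoate | CC(=O)c1c(OC(=O)c2ccc(OCc3ccccc3)c(OCc3ccccc3)c2)cc(OCC=C)cc1OCc1ccccc1 | intermediate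
6 | 1-[2-(benzyloxy)-6-hydroxy-4-(prop-2-en-1-yloxy)phenyl]-3-[3,4-bis(benzyloxy)phenyl]propane-1,3-dione | O=C(CC(=O)c1ccc(OCc2ccccc2)c(OCc2ccccc2)c1)c1c(O)cc(OCC=C)cc1OCc1ccccc1 | intermediate
7 | 5-(benzyloxy)-2-[3,4-bis(benzyloxy)phenyl]-7-(prop-2-en-1-yloxy)-4H-chromen-4-one | O=c1cc(-c2ccc(OCc3ccccc3)c(OCc3ccccc3)c2)oc2cc(OCC=C)cc(OCc3ccccc3)c12 | intermediate
8 | 5-(benzyloxy)-2-[3,4-bis(benzyloxy)phenyl]-7-hydroxy-8-(prop-2-en-1-yl)-4H-chromen-4-one | O=c1cc(-c2ccc(OCc3ccccc3)c(OCc3ccccc3)c2)oc2c(CC=C)c(O)cc(OCc3ccccc3)c12 | intermediate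
9 | 5-(benzyloxy)-2-[3,4-bis(benzyloxy)phenyl]-8-(prop-2-en-1-yl)-7-[(triisopropylsilyl)oxy]-4H-chromen-4-one | O=c1cc(-c2ccc(OCc3ccccc3)c(OCc3ccccc3)c2)oc2c(CC=C)c(O[Si](C(C)C)(C(C)C)C(C)C)cc(OCc3ccccc3)c12 | intermediate
10 | racemic 5-(benzyloxy)-2-[3,4-bis(benzyloxy)phenyl]-8-(2,3-dihydroxypropyl)-7-[(triisopropylsilyl)oxy]-4H-chromen-4-one (not isolated) | OCC(O)Cc1c(O[Si](C(C)C)(C(C)C)C(C)C)cc(OCc2ccccc2)c2c(=O)cc(-c3ccc(OCc4ccccc4)c(OCc4ccccc4)c3)oc12 | intermediate
11 | 2-{5-(benzyloxy)-2-[3,4-bis(benzyloxy)phenyl]-4-oxo-7-[(triisopropylsilyl)oxy]-4H-chromen-8-yl}acetaldehyde (Fl-acetaldehyde) | O=CCc1c(O[Si](C(C)C)(C(C)C)C(C)C)cc(OCc2ccccc2)c2c(=O)cc(-c3ccc(OCc4ccccc4)c(OCc4ccccc4)c3)oc12 | intermediate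
12 | Fl-acetaldehyde O-(diphenylphosphinyl) oxime (not isolated) | O=P(ON=CCc1c(O[Si](C(C)C)(C(C)C)C(C)C)cc(OCc2ccccc2)c2c(=O)cc(-c3ccc(OCc4ccccc4)c(OCc4ccccc4)c3)oc12)(c1ccccc1)c1ccccc1 | intermediate
13 | 2-{5-(benzyloxy)-2-[3,4-bis(benzyloxy)phenyl]-4-oxo-7-[(triisopropylsilyl)oxy]-4H-chromen-8-yl}acetonitrile (Fl-acetonitrile) | N#CCc1c(O[Si](C(C)C)(C(C)C)C(C)C)cc(OCc2ccccc2)c2c(=O)cc(-c3ccc(OCc4ccccc4)c(OCc4ccccc4)c3)oc12 | intermediate
14 | phloroglucinol (benzene-1,3,5-triol) | Oc1cc(O)cc(O)c1 | starting material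
15 | 2-(2-Fl-ethanimidoyl)benzene-1,3,5-triol, the ketimine, present as its hydrochloride (not isolated) | N=C(Cc1c(O[Si](C(C)C)(C(C)C)C(C)C)cc(OCc2ccccc2)c2c(=O)cc(-c3ccc(OCc4ccccc4)c(OCc4ccccc4)c3)oc12)c1c(O)cc(O)cc1O | intermediate
16 | 2-Fl-1-(2,4,6-trihydroxyphenyl)ethan-1-one | O=C(Cc1c(O[Si](C(C)C)(C(C)C)C(C)C)cc(OCc2ccccc2)c2c(=O)cc(-c3ccc(OCc4ccccc4)c(OCc4ccccc4)c3)oc12)c1c(O)cc(O)cc1O | intermediate
17 | 1-[4-(benzyloxy)-2,6-dihydroxyphenyl]-2-Fl-ethan-1-one | O=C(Cc1c(O[Si](C(C)C)(C(C)C)C(C)C)cc(OCc2ccccc2)c2c(=O)cc(-c3ccc(OCc4ccccc4)c(OCc4ccccc4)c3)oc12)c1c(O)cc(OCc2ccccc2)cc1O | intermediate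
18 | 4-(benzyloxy)benzyl chloride | ClCc1ccc(OCc2ccccc2)cc1 | starting material
19 | 1-[4-(benzyloxy)-2-hydroxy-6-(PBB-oxy)phenyl]-2-Fl-ethan-1-one | O=C(Cc1c(O[Si](C(C)C)(C(C)C)C(C)C)cc(OCc2ccccc2)c2c(=O)cc(-c3ccc(OCc4ccccc4)c(OCc4ccccc4)c3)oc12)c1c(O)cc(OCc2ccccc2)cc1OCc1ccc(OCc2ccccc2)cc1 | intermediate
20 | 1-ArA-2-Fl-ethan-1-one | O=C(Cc1c(O[Si](C(C)C)(C(C)C)C(C)C)cc(OCc2ccccc2)c2c(=O)cc(-c3ccc(OCc4ccccc4)c(OCc4ccccc4)c3)oc12)c1c(O[Si](C(C)C)(C(C)C)C(C)C)cc(OCc2ccccc2)cc1OCc1ccc(OCc2ccccc2)cc1 | intermediate
21 | 2-diazo-1-ArA-2-Fl-ethan-1-one | [N-]=[N+]=C(C(=O)c1c(OCc2ccc(OCc3ccccc3)cc2)cc(OCc2ccccc2)cc1O[Si](C(C)C)(C(C)C)C(C)C)c1c(O[Si](C(C)C)(C(C)C)C(C)C)cc(OCc5ccccc5)c2c(=O)cc(-c3ccc(OCc4ccccc4)c(OCc4ccccc4)c3)oc12 | intermediate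
22 | (2R,3R)-7-(benzyloxy)-2-[4-(benzyloxy)phenyl]-3-Fl-5-[(triisopropylsilyl)oxy]-2,3-dihydro-4H-chromen-4-one, cis epimer (not isolated) | O=C1c2c(O[Si](C(C)C)(C(C)C)C(C)C)cc(OCc3ccccc3)cc2O[C@@H](c2ccc(OCc3ccccc3)cc2)[C@H]1c1c(O[Si](C(C)C)(C(C)C)C(C)C)cc(OCc5ccccc5)c2c(=O)cc(-c3ccc(OCc4ccccc4)c(OCc4ccccc4)c3)oc12 | intermediate
23 | (2R,3S)-7-(benzyloxy)-2-[4-(benzyloxy)phenyl]-3-Fl-5-[(triisopropylsilyl)oxy]-2,3-dihydro-4H-chromen-4-one | O=C1c2c(O[Si](C(C)C)(C(C)C)C(C)C)cc(OCc3ccccc3)cc2O[C@@H](c2ccc(OCc3ccccc3)cc2)[C@@H]1c1c(O[Si](C(C)C)(C(C)C)C(C)C)cc(OCc5ccccc5)c2c(=O)cc(-c3ccc(OCc4ccccc4)c(OCc4ccccc4)c3)oc12 | intermediate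
24 | (2R,3S)-7-(benzyloxy)-3-{5-(benzyloxy)-2-[3,4-bis(benzyloxy)phenyl]-7-hydroxy-4-oxo-4H-chromen-8-yl}-2-[4-(benzyloxy)phenyl]-5-hydroxy-2,3-dihydro-4H-chromen-4-one | O=C1c2c(O)cc(OCc3ccccc3)cc2O[C@@H](c2ccc(OCc3ccccc3)cc2)[C@@H]1c1c(O)cc(OCc5ccccc5)c2c(=O)cc(-c3ccc(OCc4ccccc4)c(OCc4ccccc4)c3)oc12 | intermediate
25 | 5-(benzyloxy)-8-{(2R,3S)-7-(benzyloxy)-2-[4-(benzyloxy)phenyl]-5-hydroxy-4-oxo-3,4-dihydro-2H-chromen-3-yl}-2-[3,4-bis(benzyloxy)phenyl]-4-oxo-4H-chromen-7-yl hydrogen sulfate | O=C1c2c(O)cc(OCc3ccccc3)cc2O[C@@H](c2ccc(OCc3ccccc3)cc2)[C@@H]1c1c(OS(=O)(=O)O)cc(OCc5ccccc5)c2c(=O)cc(-c3ccc(OCc4ccccc4)c(OCc4ccccc4)c3)oc12 | intermediate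
26 | 2-(3,4-dihydroxyphenyl)-8-[(2R,3S)-5,7-dihydroxy-2-(4-hydroxyphenyl)-4-oxo-3,4-dihydro-2H-chromen-3-yl]-5-hydroxy-4-oxo-4H-chromen-7-yl hydrogen sulfate | O=C1c2c(O)cc(O)cc2O[C@@H](c2ccc(O)cc2)[C@@H]1c1c(OS(=O)(=O)O)cc(O)c2c(=O)cc(-c3ccc(O)c(O)c3)oc12 | target

## Step count and least certain steps

Total: 18 steps. Longest linear sequence: 18 steps (steps 1 to 18, from 1); compounds 4, 14 and 18 enter as purchased reactants.

**Step 15 (key step).** The most likely failure is attack of the ether oxygen O1 on the carbene to give a five-membered oxonium ylide, followed by a 1,2-shift of the electron-rich benzyl group to C3, which would give a benzofuranone in place of the chromanone. A Wolff-type rearrangement of the diaryl diazo ketone is a second possibility. Facial discrimination may also be poor, because the carbene carbon lies between two di-ortho-substituted arenes that keep the chiral ligands at a distance. The fallback gives up the carbene and closes ring C by condensation. It sets out from dihydroxy ketone 17, in which either of the two equivalent ortho hydroxyls can serve as O1. Condensation with commercial 4-(benzyloxy)benzaldehyde under pyrrolidine in EtOH is the known way from 2-hydroxydeoxybenzoins to trans-2,3-diarylchroman-4-ones (Knoevenagel-type condensation, then 6-endo oxa-Michael closure). It should give the trans chromanone with a free 5-OH as the racemate, that is (2R,3S)-7-(benzyloxy)-2-[4-(benzyloxy)phenyl]-3-Fl-5-hydroxy-2,3-dihydro-4H-chromen-4-one F1 together with its (2S,3R) enantiomer F2. Preparative chromatography on a chiral stationary phase should separate F1, and TBAF with AcOH in THF removes its remaining silyl group to give diol 24. The route continues with step 17.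

**Step 10.** The flavone may separate from the ethereal HCl as its oxonium salt and react slowly, and the long exposure to acid may then cost the benzyl ether on O5'' or the silyl ether on O7''. The fallback replaces the acid-mediated acylation by a carbanion addition. It sets out from aldehyde 11 and phloroglucinol 14. MOMCl with DIPEA converts 14 into 1,3,5-tris(methoxymethoxy)benzene F3, and NBS in CH2Cl2 gives 2-bromo-1,3,5-tris(methoxymethoxy)benzene F4. Bromine–lithium exchange with n-BuLi in THF at −78 °C gives [2,4,6-tris(methoxymethoxy)phenyl]lithium F5, which is added to 11 to give the racemic carbinol 2-Fl-1-[2,4,6-tris(methoxymethoxy)phenyl]ethan-1-ol F6. Dess–Martin oxidation gives the ketone 2-Fl-1-[2,4,6-tris(methoxymethoxy)phenyl]ethan-1-one F7, and HCl in MeOH/THF at rt to 40 °C removes the three acetal groups to give triol 16. The route resumes at step 11.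

**Step 17.** Sulfation may be slow at the hindered O7''–H, and forcing it may then bring in the chelated O5–H as well. The fallback removes the free O5–H from the sulfation step by a change of protecting group. It sets out from phenol 19. Alkylation of the chelated hydroxyl with chloride 18 (K2CO3, DMF, 60 °C) should give 1-[4-(benzyloxy)-2,6-bis(PBB-oxy)phenyl]-2-Fl-ethan-1-one F8, and diazo transfer as in step 14 gives the diazo ketone 2-diazo-1-[4-(benzyloxy)-2,6-bis(PBB-oxy)phenyl]-2-Fl-ethan-1-one F9. Insertion as in step 15, where either of the two equivalent ortho ethers leads to the same product, gives (2R,3S)-7-(benzyloxy)-2-[4-(benzyloxy)phenyl]-3-Fl-5-(PBB-oxy)-2,3-dihydro-4H-chromen-4-one F10. TBAF with AcOH frees O7''–H as the only hydroxyl group in the 7''-phenol F11, SO3·pyridine gives the 7''-hydrogen sulfate F12, and hydrogenolysis on Pd/C removes the benzyl ethers and the PBB group and gives 26.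

**Step 18.** Hydrogenolysis may cut the benzylic C2–O1 bond of ring C (opening to a dihydrochalcone) or saturate C2''=C3'' before the last benzyl ether has gone. The sulfate may also be lost if the medium turns acidic. The fallback is a hydrogen-free end game that sets out from diol 24. 2,2,2-Trichloroethyl chlorosulfate with Et3N and DMAP in THF at 0 °C should react at the free O7''–H and give the protected sulfate diester, the 7''-(2,2,2-trichloroethyl sulfate) of 24, F13. BCl3 with pentamethylbenzene in CH2Cl2 at −78 °C removes all benzyl groups and gives the debenzylated trichloroethyl sulfate F14. Zn dust with HCO2NH4 in MeOH removes the trichloroethyl group and gives 26.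

**Step 6.** The allyl group may migrate to C6'' instead of C8'', since both ortho positions are open and only the bond fixation of the chromone favours C8''. The fallback moves the sigmatropic shift to the acetophenone stage, where the hydrogen bond to the acetyl group directs it. It sets out from 3. Heating in N,N-diethylaniline should place the allyl group between O4 and the chelated hydroxyl and give 1-[6-(benzyloxy)-2,4-dihydroxy-3-(prop-2-en-1-yl)phenyl]ethan-1-one F15. MOMCl with DIPEA protects the free 4-OH as the methoxymethyl ether 1-[6-(benzyloxy)-2-hydroxy-4-(methoxymethoxy)-3-(prop-2-en-1-yl)phenyl]ethan-1-one F16. Esterification of the remaining phenol with acid 4 (DIC, DMAP) gives the aryl ester 2-acetyl-3-(benzyloxy)-5-(methoxymethoxy)-6-(prop-2-en-1-yl)phenyl 3,4-bis(benzyloxy)benzoate F17, and KOtBu in THF gives the 1,3-diketone 1-[6-(benzyloxy)-2-hydroxy-4-(methoxymethoxy)-3-(prop-2-en-1-yl)phenyl]-3-[3,4-bis(benzyloxy)phenyl]propane-1,3-dione F18. Aqueous HCl in THF at 50 °C closes the pyranone and removes the methoxymethyl group in the same operation, giving 8. The route resumes at step 7.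

## Further compounds

F1 | step 15 | (2R,3S)-7-(benzyloxy)-2-[4-(benzyloxy)phenyl]-3-Fl-5-hydroxy-2,3-dihydro-4H-chromen-4-one | O=C1c2c(O)cc(OCc3ccccc3)cc2O[C@@H](c2ccc(OCc3ccccc3)cc2)[C@@H]1c1c(O[Si](C(C)C)(C(C)C)C(C)C)cc(OCc5ccccc5)c2c(=O)cc(-c3ccc(OCc4ccccc4)c(OCc4ccccc4)c3)oc12
F2 | step 15 | (2S,3R)-7-(benzyloxy)-2-[4-(benzyloxy)phenyl]-3-Fl-5-hydroxy-2,3-dihydro-4H-chromen-4-one (enantiomer of F1) | O=C1c2c(O)cc(OCc3ccccc3)cc2O[C@H](c2ccc(OCc3ccccc3)cc2)[C@H]1c1c(O[Si](C(C)C)(C(C)C)C(C)C)cc(OCc5ccccc5)c2c(=O)cc(-c3ccc(OCc4ccccc4)c(OCc4ccccc4)c3)oc12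
F3 | step 10 | 1,3,5-tris(methoxymethoxy)benzene | COCOc1cc(OCOC)cc(OCOC)c1
F4 | step 10 | 2-bromo-1,3,5-tris(methoxymethoxy)benzene | COCOc1cc(OCOC)c(Br)c(OCOC)c1
F5 | step 10 | [2,4,6-tris(methoxymethoxy)phenyl]lithium | [Li]c1c(OCOC)cc(OCOC)cc1OCOC
F6 | step 10 | racemic 2-Fl-1-[2,4,6-tris(methoxymethoxy)phenyl]ethan-1-ol | OC(Cc1c(O[Si](C(C)C)(C(C)C)C(C)C)cc(OCc2ccccc2)c2c(=O)cc(-c3ccc(OCc4ccccc4)c(OCc4ccccc4)c3)oc12)c1c(OCOC)cc(OCOC)cc1OCOC
F7 | step 10 | 2-Fl-1-[2,4,6-tris(methoxymethoxy)phenyl]ethan-1-one | O=C(Cc1c(O[Si](C(C)C)(C(C)C)C(C)C)cc(OCc2ccccc2)c2c(=O)cc(-c3ccc(OCc4ccccc4)c(OCc4ccccc4)c3)oc12)c1c(OCOC)cc(OCOC)cc1OCOC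
F8 | step 17 | 1-[4-(benzyloxy)-2,6-bis(PBB-oxy)phenyl]-2-Fl-ethan-1-one | O=C(Cc1c(O[Si](C(C)C)(C(C)C)C(C)C)cc(OCc2ccccc2)c2c(=O)cc(-c3ccc(OCc4ccccc4)c(OCc4ccccc4)c3)oc12)c1c(OCc2ccc(OCc3ccccc3)cc2)cc(OCc2ccccc2)cc1OCc1ccc(OCc2ccccc2)cc1
F9 | step 17 | 2-diazo-1-[4-(benzyloxy)-2,6-bis(PBB-oxy)phenyl]-2-Fl-ethan-1-one | [N-]=[N+]=C(C(=O)c1c(OCc2ccc(OCc3ccccc3)cc2)cc(OCc2ccccc2)cc1OCc1ccc(OCc2ccccc2)cc1)c1c(O[Si](C(C)C)(C(C)C)C(C)C)cc(OCc5ccccc5)c2c(=O)cc(-c3ccc(OCc4ccccc4)c(OCc4ccccc4)c3)oc12
F10 | step 17 | (2R,3S)-7-(benzyloxy)-2-[4-(benzyloxy)phenyl]-3-Fl-5-(PBB-oxy)-2,3-dihydro-4H-chromen-4-one | O=C1c2c(OCc3ccc(OCc4ccccc4)cc3)cc(OCc3ccccc3)cc2O[C@@H](c2ccc(OCc3ccccc3)cc2)[C@@H]1c1c(O[Si](C(C)C)(C(C)C)C(C)C)cc(OCc5ccccc5)c2c(=O)cc(-c3ccc(OCc4ccccc4)c(OCc4ccccc4)c3)oc12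
F11 | step 17 | (2R,3S)-7-(benzyloxy)-3-{5-(benzyloxy)-2-[3,4-bis(benzyloxy)phenyl]-7-hydroxy-4-oxo-4H-chromen-8-yl}-2-[4-(benzyloxy)phenyl]-5-(PBB-oxy)-2,3-dihydro-4H-chromen-4-one | O=C1c2c(OCc3ccc(OCc4ccccc4)cc3)cc(OCc3ccccc3)cc2O[C@@H](c2ccc(OCc3ccccc3)cc2)[C@@H]1c1c(O)cc(OCc5ccccc5)c2c(=O)cc(-c3ccc(OCc4ccccc4)c(OCc4ccccc4)c3)oc12
F12 | step 17 | 5-(benzyloxy)-8-{(2R,3S)-7-(benzyloxy)-2-[4-(benzyloxy)phenyl]-4-oxo-5-(PBB-oxy)-3,4-dihydro-2H-chromen-3-yl}-2-[3,4-bis(benzyloxy)phenyl]-4-oxo-4H-chromen-7-yl hydrogen sulfate | O=C1c2c(OCc3ccc(OCc4ccccc4)cc3)cc(OCc3ccccc3)cc2O[C@@H](c2ccc(OCc3ccccc3)cc2)[C@@H]1c1c(OS(=O)(=O)O)cc(OCc5ccccc5)c2c(=O)cc(-c3ccc(OCc4ccccc4)c(OCc4ccccc4)c3)oc12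
F13 | step 18 | 5-(benzyloxy)-8-{(2R,3S)-7-(benzyloxy)-2-[4-(benzyloxy)phenyl]-5-hydroxy-4-oxo-3,4-dihydro-2H-chromen-3-yl}-2-[3,4-bis(benzyloxy)phenyl]-4-oxo-4H-chromen-7-yl 2,2,2-trichloroethyl sulfate | O=C1c2c(O)cc(OCc3ccccc3)cc2O[C@@H](c2ccc(OCc3ccccc3)cc2)[C@@H]1c1c(OS(=O)(=O)OCC(Cl)(Cl)Cl)cc(OCc5ccccc5)c2c(=O)cc(-c3ccc(OCc4ccccc4)c(OCc4ccccc4)c3)oc12
F14 | step 18 | 2-(3,4-dihydroxyphenyl)-8-[(2R,3S)-5,7-dihydroxy-2-(4-hydroxyphenyl)-4-oxo-3,4-dihydro-2H-chromen-3-yl]-5-hydroxy-4-oxo-4H-chromen-7-yl 2,2,2-trichloroethyl sulfate | O=C1c2c(O)cc(O)cc2O[C@@H](c2ccc(O)cc2)[C@@H]1c1c(OS(=O)(=O)OCC(Cl)(Cl)Cl)cc(O)c2c(=O)cc(-c3ccc(O)c(O)c3)oc12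
F15 | step 6 | 1-[6-(benzyloxy)-2,4-dihydroxy-3-(prop-2-en-1-yl)phenyl]ethan-1-one | CC(=O)c1c(O)c(CC=C)c(O)cc1OCc1ccccc1
F16 | step 6 | 1-[6-(benzyloxy)-2-hydroxy-4-(methoxymethoxy)-3-(prop-2-en-1-yl)phenyl]ethan-1-one | CC(=O)c1c(O)c(CC=C)c(OCOC)cc1OCc1ccccc1
F17 | step 6 | 2-acetyl-3-(benzyloxy)-5-(methoxymethoxy)-6-(prop-2-en-1-yl)phenyl 3,4-bis(benzyloxy)benzoate | CC(=O)c1c(OC(=O)c2ccc(OCc3ccccc3)c(OCc3ccccc3)c2)c(CC=C)c(OCOC)cc1OCc1ccccc1
F18 | step 6 | 1-[6-(benzyloxy)-2-hydroxy-4-(methoxymethoxy)-3-(prop-2-en-1-yl)phenyl]-3-[3,4-bis(benzyloxy)phenyl]propane-1,3-dione | O=C(CC(=O)c1ccc(OCc2ccccc2)c(OCc2ccccc2)c1)c1c(O)c(CC=C)c(OCOC)cc1OCc1ccccc1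
A1 | alternative 1 | protected trans-flavanone–flavone with a 7''-O-allyl group | O=C1c2c(OCc3ccccc3)cc(OCc3ccccc3)cc2O[C@@H](c2ccc(OCc3ccccc3)cc2)[C@@H]1c1c(OCC=C)cc(OCc5ccccc5)c2c(=O)cc(-c3ccc(OCc4ccccc4)c(OCc4ccccc4)c3)oc12
A2 | alternative 2 | spiro-lactone flavan-4-ol | O[C@H]1c2c(OCc3ccccc3)cc(OCc3ccccc3)cc2O[C@@H](c2ccc(OCc3ccccc3)cc2)[C@@]12C(=O)Oc1cc(OCc3ccccc3)c3c(=O)cc(-c4ccc(OCc5ccccc5)c(OCc5ccccc5)c4)oc3c12
A3 | alternative 3 | protected 3-hydroxyflavanone–flavone | O=C1c2c(OCc3ccccc3)cc(OCc3ccccc3)cc2O[C@@H](c2ccc(OCc3ccccc3)cc2)[C@]1(O)c1c(OCC=C)cc(OCc5ccccc5)c2c(=O)cc(-c3ccc(OCc4ccccc4)c(OCc4ccccc4)c3)oc12
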